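## Retrosynthetic overview

1. Superstolide A (33) comes from decalin-macrolide 31 by C13 carbamoylation, then N-Boc cleavage with O25→N acetyl transfer.
2. 31 comes from a transannular Diels–Alder reaction (TADA) of the 24-membered octaene 30, which is closed at C15–C16 by a Ni-electrocatalytic alkenyl–alkenyl reductive macrocyclisation of bromo-iodo seco-ester 29.
3. 29 comes from a Horner–Wadsworth–Emmons (HWE) union at C2=C3 of tetraenal 10 (C3–C15) and phosphonoacetate 28 (C1–C2 + C16–C27).
4. 10 comes from the statin side-chain aldehyde 1 (C11, C13 purchased) by lactonisation, O-methylation, iodo-Wittig and Stille coupling. 28 comes from (R)-Roche ester and N-Boc-D-alaninol by anti-aldol, Evans–Tishchenko reduction and Takai/Stille/Takai homologation.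
5. Ring order: the 24-membered macrocycle first (electrochemical), then both six-membered rings of the cis-decalin and the 16-membered lactone together in the TADA.

Assumption: telescoped one-pot operations (steps 10, 24, 26) are counted as single steps; atom numbers C1–C27 follow superstolide numbering.

## Route

**Fragment C3–C15**

Step 1
Reactants: 1, tert-butyl 2-[(4R,6S)-6-formyl-2,2-dimethyl-1,3-dioxan-4-yl]acetate
Product: 2, tert-butyl 2-[(4R,6S)-6-[(E)-2-bromoethenyl]-2,2-dimethyl-1,3-dioxan-4-yl]acetate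
Conditions: CrBr2 (from CrBr3, LiAlH4), CHBr3, THF, 50 °C
Reagents that add atoms: bromoform, BrC(Br)Br
Why: Takai–Utimoto haloform olefination gives the (E)-bromoalkene under non-basic conditions, so the α-alkoxy stereocentre (C13) is not epimerised; C11 and C13 are purchased in 1.

Step 2
Reactants: 2
Product: 3, (4R,6S)-6-[(E)-2-bromoethenyl]-4-hydroxyoxan-2-one
Conditions: TFA, CH2Cl2 (1:4), 0 °C → rt; PhMe azeotrope
Reagents that add atoms: none
Why: Acidolysis removes the acetonide and tert-butyl ester and the 5-hydroxy acid closes to the δ-lactone (statin-type lactonisation), which ties up O13 and leaves O11–H free.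

Step 3
Reactants: 3
Product: 4, (4R,6S)-6-[(E)-2-bromoethenyl]-4-methoxyoxan-2-one
Conditions: Me3OBF4, Proton Sponge, CH2Cl2, rt
Reagents that add atoms: trimethyloxonium tetrafluoroborate, C[O+](C)C.F[B-](F)(F)F
Why: Meerwein-salt O-methylation with a non-nucleophilic base installs the C11 methyl ether without β-elimination of the β-hydroxy lactone.

Step 4
Reactants: 4
Product: 5, (4R,6S)-6-[(E)-2-bromoethenyl]-4-methoxyoxan-2-ol (lactol, anomeric mixture)
Conditions: DIBAL-H, CH2Cl2, −78 °C
Reagents that add atoms: none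
Why: Partial reduction of a δ-lactone stops at the lactol because the tetrahedral aluminate is stable at −78 °C.

Step 5
Reactants: 5
Product: 6, (1E,3S,5S,7Z)-1-bromo-8-iodo-5-methoxynona-1,7-dien-3-ol
Conditions: [EtPPh3]I, n-BuLi, THF; I2, −78 °C; NaHMDS, −20 °C; then 5 (as Na lactolate), THF/DMPU, −78 → 0 °C
Reagents that add atoms: ethyltriphenylphosphonium iodide, CC[P+](c1ccccc1)(c1ccccc1)c1ccccc1.[I-]; iodine, II
Why: Stork–Zhao-type Wittig olefination of the ring-opened hydroxy aldehyde with the α-iodoethylidene ylide gives the (Z)-2-iodoalkene (iodine cis to C10, the dienophile geometry) and frees O13–H.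

Step 6
Reactants: 7, (Z)-3-methylpent-2-en-4-yn-1-ol
Product: 8, (2Z,4E)-3-methyl-5-(tributylstannyl)penta-2,4-dien-1-ol
Conditions: Bu3SnH, PdCl2(PPh3)2 (2 mol %), THF, 0 °C
Reagents that add atoms: tributyltin hydride, CCCC[SnH](CCCC)CCCC
Why: Pd-catalysed syn-hydrostannation of the terminal alkyne gives the (E)-alkenylstannane; the Z trisubstituted C4=C5 alkene is purchased in 7.

Step 7
Reactants: 8
Product: 9, (2Z,4E)-3-methyl-5-(tributylstannyl)penta-2,4-dienal
Conditions: MnO2, CH2Cl2, rt
Reagents that add atoms: none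
Why: MnO2 oxidises the allylic alcohol to the enal without destannylation or Z→E isomerisation.

Step 8
Reactants: 6; 9
Product: 10, (2Z,4E,6Z,9S,11S,12E)-13-bromo-11-hydroxy-9-methoxy-3,6-dimethyltrideca-2,4,6,12-tetraenal
Conditions: Pd(PPh3)4 (5 mol %), CuTC, [Bu4N][Ph2PO2], DMF, rt, dark
Reagents that add atoms: none
Why: Copper-assisted Stille coupling at rt engages the C–I bond selectively over the alkenyl bromide and proceeds with retention at both sp2 carbons, forming C7–C8.

**Fragment C1–C2 + C16–C27**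

Step 9
Reactants: 11, methyl (R)-3-hydroxy-2-methylpropanoate
Product: 12, methyl (R)-3-(benzyloxy)-2-methylpropanoate
Conditions: BnOC(=NH)CCl3, TfOH (cat.), CH2Cl2–cyclohexane, rt
Reagents that add atoms: benzyl 2,2,2-trichloroacetimidate, N=C(OCc1ccccc1)C(Cl)(Cl)Cl
Why: Acid-catalysed imidate benzylation protects the alcohol without racemising the α-stereocentre (C22, purchased).

Step 10
Reactants: 12
Product: 13, (R)-1-(benzyloxy)-2-methylpentan-3-one
Conditions: MeNH(OMe)·HCl, i-PrMgCl, THF, −20 °C; then EtMgBr, 0 °C (one pot)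
Reagents that add atoms: ethylmagnesium bromide, CC[Mg]Br
Why: In situ Weinreb amide formation followed by Grignard addition to the stable chelate gives the ethyl ketone without over-addition or epimerisation.

Step 11
Reactants: 14, tert-butyl N-[(2R)-1-hydroxypropan-2-yl]carbamate (N-Boc-D-alaninol)
Product: 15, tert-butyl N-[(2R)-1-oxopropan-2-yl]carbamate (N-Boc-D-alaninal)
Conditions: Dess–Martin periodinane, NaHCO3, CH2Cl2, 0 °C; used at once
Reagents that add atoms: none
Why: Buffered Dess–Martin oxidation gives the configurationally labile α-amino aldehyde without racemisation (C26 purchased).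

Step 12
Reactants: 13; 15
Product: 16, tert-butyl N-[(2R,3S,4R,6R)-7-(benzyloxy)-3-hydroxy-4,6-dimethyl-5-oxoheptan-2-yl]carbamate
Conditions: (c-Hex)2BCl, Et3N, Et2O, 0 °C; then 15, −78 → −20 °C; H2O2, MeOH, pH 7 buffer
Reagents that add atoms: none
Why: Paterson anti-aldol: the (E)-enol dicyclohexylborinate reacts through a chair transition state in which the α′-stereocentre (C22) fixes the enolate face, giving 22,24-anti and 24,25-anti; this is matched with Felkin–Anh addition to the α-amino aldehyde, giving 25,26-anti.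

Step 13
Reactants: 16
Product: 17, (2R,3S,4S,5R,6R)-7-(benzyloxy)-2-[(tert-butoxycarbonyl)amino]-5-hydroxy-4,6-dimethylheptan-3-yl acetate
Conditions: SmI2 (30 mol %), CH3CHO, THF, −10 °C
Reagents that add atoms: acetaldehyde, CC=O
Why: Evans–Tishchenko reduction delivers hydride intramolecularly from the Sm-bound hemiacetal, setting C23 1,3-anti to C25; it leaves C23–OH free and places the future N-acetyl group on O25.

Step 14
Reactants: 17
Product: 18, (2R,3S,4S,5R,6R)-2-[(tert-butoxycarbonyl)amino]-5,7-dihydroxy-4,6-dimethylheptan-3-yl acetate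
Conditions: H2 (1 atm), 10% Pd/C, EtOAc, rt
Reagents that add atoms: none
Why: Hydrogenolysis removes the benzyl ether cleanly at the last stage where the molecule has no alkene.

Step 15
Reactants: 18
Product: 19, (2R,3S,4S,5S,6S)-2-[(tert-butoxycarbonyl)amino]-5-hydroxy-4,6-dimethyl-7-oxoheptan-3-yl acetate
Conditions: TEMPO (cat.), PhI(OAc)2, CH2Cl2, rt
Reagents that add atoms: none
Why: Oxoammonium oxidation is selective for the primary alcohol over the hindered secondary C23–OH and is neutral, so no epimerisation or acetate migration occurs.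

Step 16
Reactants: 19
Product: 20, (2R,3S,4S,5R,6R,7E)-2-[(tert-butoxycarbonyl)amino]-5-hydroxy-8-iodo-4,6-dimethyloct-7-en-3-yl acetate
Conditions: CrCl2, CHI3, THF–dioxane, 0 °C → rt
Reagents that add atoms: iodoform, IC(I)I
Why: Takai iodo-olefination gives the (E)-alkenyl iodide (C20=C21) without base, so the α-methyl stereocentre and the acetate position are preserved.

Step 17
Reactants: 21, ethyl but-2-ynoate
Product: 22, ethyl (E)-3-(tributylstannyl)but-2-enoate
Conditions: Bu3SnLi (from (Bu3Sn)2, n-BuLi), CuBr·SMe2, THF, −78 °C; MeOH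
Reagents that add atoms: hexabutylditin, CCCC[Sn](CCCC)(CCCC)[Sn](CCCC)(CCCC)CCCC
Why: Piers stannylcupration adds Sn–Cu syn across the ynoate, and kinetic protonation at −78 °C gives the (E)-β-stannyl enoate (tin trans to the ester).

Step 18
Reactants: 22
Product: 23, (E)-3-(tributylstannyl)but-2-en-1-ol
Conditions: DIBAL-H, CH2Cl2, −78 °C
Reagents that add atoms: none
Why: 1,2-Reduction of the enoate gives the allylic alcohol with the alkenylstannane intact.

Step 19
Reactants: 23
Product: 24, (E)-3-(tributylstannyl)but-2-enal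
Conditions: MnO2, CH2Cl2, rt
Reagents that add atoms: none
Why: Mild allylic oxidation gives the enal without protodestannylation.

Step 20
Reactants: 20; 24
Product: 25, (2R,3S,4S,5R,6R,7E,9E)-2-[(tert-butoxycarbonyl)amino]-5-hydroxy-4,6,9-trimethyl-11-oxoundeca-7,9-dien-3-yl acetate
Conditions: Pd(PPh3)4 (5 mol %), CuTC, [Bu4N][Ph2PO2], DMF, rt
Reagents that add atoms: none
Why: Stille coupling with retention forms C19–C20 and fixes the (18E,20E)-diene, with the C19 methyl carried in by the stannane.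

Step 21
Reactants: 25
Product: 26, (2R,3S,4S,5R,6R,7E,9E,11E)-2-[(tert-butoxycarbonyl)amino]-5-hydroxy-12-iodo-4,6,9-trimethyldodeca-7,9,11-trien-3-yl acetate
Conditions: CrCl2, CHI3, THF–dioxane, 0 °C
Reagents that add atoms: iodoform, IC(I)I
Why: Takai olefination of the dienal gives the (E)-iodotriene (C16=C17) chemoselectively in the presence of the ester, carbamate and free alcohol.

Step 22
Reactants: 26; 27, 2-(diethoxyphosphoryl)acetic acid
Product: 28, (2R,3S,4S,5R,6R,7E,9E,11E)-3-acetoxy-2-[(tert-butoxycarbonyl)amino]-12-iodo-4,6,9-trimethyldodeca-7,9,11-trien-5-yl 2-(diethoxyphosphoryl)acetate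
Conditions: DCC, DMAP (cat.), CH2Cl2, 0 °C → rt
Reagents that add atoms: none beyond 27
Why: Steglich esterification acylates the only free hydroxyl (hindered C23–OH) with the phosphonoacetic acid; the O25 acetate and NHBoc do not react.

**Union, macrocyclisation and completion**

Step 23
Reactants: 10; 28
Product: 29, the C23 ester of (2E,4Z,6E,8Z,11S,13S,14E)-15-bromo-13-hydroxy-11-methoxy-5,8-dimethylpentadeca-2,4,6,8,14-pentaenoic acid with the alcohol part of 28 (bromo-iodo seco-ester)
Conditions: LiCl, i-Pr2NEt, MeCN, rt, dark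
Reagents that add atoms: none
Why: Masamune–Roush Horner–Wadsworth–Emmons olefination forms C2=C3 (E) and joins the fragments under a mild amine base that preserves the 4Z enal geometry and the acetate.

Step 24
Reactants: 29
Product: 31, 13-O-descarbamoyl-25-O-acetyl-N-deacetyl-N-Boc-superstolide A, formed through the non-isolated 24-membered (2E,4Z,6E,8Z,14E,16E,18E,20E)-octaene macrolactone 30
Conditions: NiBr2·dme (25 mol %), 4,4′-di-tert-butyl-2,2′-bipyridine (30 mol %), LiBr, DMA, undivided cell, RVC cathode held at −1.2 V vs Ag/AgCl, Zn sacrificial anode, syringe-pump addition of 29 to 1 mM, rt, dark; then 45 °C, 12 h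
Reagents that add atoms: none
Why: Proposed new method: cathodically generated Ni(0) inserts into the dienyl C16–I bond, the alkenyl–Ni(II) is reduced to alkenyl–Ni(I), this adds the C15–Br bond intramolecularly, and C(sp2)–C(sp2) reductive elimination from Ni(III) closes the 24-membered ring with retention of both alkene geometries; the potential is held below the reduction wave of the tetraenoate and slow Ni(0) generation at high dilution favours ring closure over dimerisation; the closest known chemistry is Ni-catalysed reductive (electrochemical or Zn/Mn-driven) coupling of alkenyl halides to 1,3-dienes and Ni cross-electrophile coupling, and a macrocyclising alkenyl–alkenyl version has not been shown; the new C14–C17 diene then undergoes a transannular Diels–Alder reaction with the C8=C9 dienophile (endo to the trienoate, tether chair-like with OMe and OH equatorial), so C11 and C13 set C8, C9, C14 and C17 of the cis-decalin.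

Step 25
Reactants: 31
Product: 32, 25-O-acetyl-N-deacetyl-N-Boc-superstolide A
Conditions: Cl3CC(O)NCO, CH2Cl2, 0 °C; then neutral Al2O3
Reagents that add atoms: trichloroacetyl isocyanate, O=C=NC(=O)C(Cl)(Cl)Cl
Why: Kočovský carbamoylation: the only free hydroxyl (C13–OH) adds to the isocyanate and the trichloroacetyl group is removed on alumina without touching the acetate or lactone.

Step 26
Reactants: 32
Product: 33, superstolide A
Conditions: TMSOTf, 2,6-lutidine, CH2Cl2, 0 °C; MeOH; then pH 8 phosphate buffer/THF, rt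
Reagents that add atoms: none
Why: Silyl-triflate cleavage of the Boc group (via the silyl carbamate) frees the C26 amine, which takes the adjacent O25 acetyl by O→N acyl transfer through a five-membered intermediate, giving the acetamide and the free C25–OH.

## Compound list

1 | tert-butyl 2-[(4R,6S)-6-formyl-2,2-dimethyl-1,3-dioxan-4-yl]acetate | CC1(C)O[C@@H](CC(=O)OC(C)(C)C)C[C@@H](C=O)O1 | starting material
2 | tert-butyl 2-[(4R,6S)-6-[(E)-2-bromoethenyl]-2,2-dimethyl-1,3-dioxan-4-yl]acetate | CC1(C)O[C@@H](CC(=O)OC(C)(C)C)C[C@@H](/C=C/Br)O1 | intermediate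
3 | (4R,6S)-6-[(E)-2-bromoethenyl]-4-hydroxyoxan-2-one | O[C@@H]1C[C@@H](/C=C/Br)OC(=O)C1 | intermediate
4 | (4R,6S)-6-[(E)-2-bromoethenyl]-4-methoxyoxan-2-one | CO[C@@H]1C[C@@H](/C=C/Br)OC(=O)C1 | intermediate
5 | (4R,6S)-6-[(E)-2-bromoethenyl]-4-methoxyoxan-2-ol | CO[C@@H]1C[C@@H](/C=C/Br)OC(O)C1 | intermediate
6 | (1E,3S,5S,7Z)-1-bromo-8-iodo-5-methoxynona-1,7-dien-3-ol | CO[C@@H](C/C=C(/C)I)C[C@H](O)/C=C/Br | intermediate
7 | (Z)-3-methylpent-2-en-4-yn-1-ol | OC/C=C(C)\C#C | starting material
8 | (2Z,4E)-3-methyl-5-(tributylstannyl)penta-2,4-dien-1-ol | OC/C=C(C)\C=C\[Sn](CCCC)(CCCC)CCCC | intermediate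
9 | (2Z,4E)-3-methyl-5-(tributylstannyl)penta-2,4-dienal | O=C/C=C(C)\C=C\[Sn](CCCC)(CCCC)CCCC | intermediate
10 | (2Z,4E,6Z,9S,11S,12E)-13-bromo-11-hydroxy-9-methoxy-3,6-dimethyltrideca-2,4,6,12-tetraenal | CO[C@@H](C/C=C(/C)\C=C\C(C)=C/C=O)C[C@H](O)/C=C/Br | intermediate
11 | methyl (R)-3-hydroxy-2-methylpropanoate | OC[C@@H](C)C(=O)OC | starting material
12 | methyl (R)-3-(benzyloxy)-2-methylpropanoate | c1ccccc1COC[C@@H](C)C(=O)OC | intermediate
13 | (R)-1-(benzyloxy)-2-methylpentan-3-one | c1ccccc1COC[C@@H](C)C(=O)CC | intermediate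
14 | tert-butyl N-[(2R)-1-hydroxypropan-2-yl]carbamate | OC[C@@H](C)NC(=O)OC(C)(C)C | starting material
15 | tert-butyl N-[(2R)-1-oxopropan-2-yl]carbamate | O=C[C@@H](C)NC(=O)OC(C)(C)C | intermediate
16 | tert-butyl N-[(2R,3S,4R,6R)-7-(benzyloxy)-3-hydroxy-4,6-dimethyl-5-oxoheptan-2-yl]carbamate | c1ccccc1COC[C@@H](C)C(=O)[C@H](C)[C@H](O)[C@@H](C)NC(=O)OC(C)(C)C | intermediate
17 | (2R,3S,4S,5R,6R)-7-(benzyloxy)-2-[(tert-butoxycarbonyl)amino]-5-hydroxy-4,6-dimethylheptan-3-yl acetate | c1ccccc1COC[C@@H](C)[C@H]([C@H](C)[C@H](OC(C)=O)[C@@H](C)NC(=O)OC(C)(C)C)O | intermediate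
18 | (2R,3S,4S,5R,6R)-2-[(tert-butoxycarbonyl)amino]-5,7-dihydroxy-4,6-dimethylheptan-3-yl acetate | OC[C@@H](C)[C@H]([C@H](C)[C@H](OC(C)=O)[C@@H](C)NC(=O)OC(C)(C)C)O | intermediate
19 | (2R,3S,4S,5S,6S)-2-[(tert-butoxycarbonyl)amino]-5-hydroxy-4,6-dimethyl-7-oxoheptan-3-yl acetate | O=C[C@@H](C)[C@H]([C@H](C)[C@H](OC(C)=O)[C@@H](C)NC(=O)OC(C)(C)C)O | intermediate
20 | (2R,3S,4S,5R,6R,7E)-2-[(tert-butoxycarbonyl)amino]-5-hydroxy-8-iodo-4,6-dimethyloct-7-en-3-yl acetate | I/C=C/[C@@H](C)[C@H]([C@H](C)[C@H](OC(C)=O)[C@@H](C)NC(=O)OC(C)(C)C)O | intermediate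
21 | ethyl but-2-ynoate | CC#CC(=O)OCC | starting material
22 | ethyl (E)-3-(tributylstannyl)but-2-enoate | CCOC(=O)/C=C(C)/[Sn](CCCC)(CCCC)CCCC | intermediate
23 | (E)-3-(tributylstannyl)but-2-en-1-ol | OC/C=C(C)/[Sn](CCCC)(CCCC)CCCC | intermediate
24 | (E)-3-(tributylstannyl)but-2-enal | O=C/C=C(C)/[Sn](CCCC)(CCCC)CCCC | intermediate
25 | (2R,3S,4S,5R,6R,7E,9E)-2-[(tert-butoxycarbonyl)amino]-5-hydroxy-4,6,9-trimethyl-11-oxoundeca-7,9-dien-3-yl acetate | O=C/C=C(C)/C=C/[C@@H](C)[C@H]([C@H](C)[C@H](OC(C)=O)[C@@H](C)NC(=O)OC(C)(C)C)O | intermediate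
26 | (2R,3S,4S,5R,6R,7E,9E,11E)-2-[(tert-butoxycarbonyl)amino]-5-hydroxy-12-iodo-4,6,9-trimethyldodeca-7,9,11-trien-3-yl acetate | I/C=C/C=C(C)/C=C/[C@@H](C)[C@H]([C@H](C)[C@H](OC(C)=O)[C@@H](C)NC(=O)OC(C)(C)C)O | intermediate
27 | 2-(diethoxyphosphoryl)acetic acid | OC(=O)CP(=O)(OCC)OCC | starting material
28 | (2R,3S,4S,5R,6R,7E,9E,11E)-3-acetoxy-2-[(tert-butoxycarbonyl)amino]-12-iodo-4,6,9-trimethyldodeca-7,9,11-trien-5-yl 2-(diethoxyphosphoryl)acetate | I/C=C/C=C(C)/C=C/[C@@H](C)[C@H]([C@H](C)[C@H](OC(C)=O)[C@@H](C)NC(=O)OC(C)(C)C)OC(=O)CP(=O)(OCC)OCC | intermediate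
29 | bromo-iodo seco-ester: C23 ester of the (2E,4Z,6E,8Z,14E)-15-bromo-13-hydroxy-11-methoxy-5,8-dimethylpentadecapentaenoic acid with the C16-iodotriene alcohol | I/C=C/C=C(C)/C=C/[C@@H](C)[C@H]([C@H](C)[C@H](OC(C)=O)[C@@H](C)NC(=O)OC(C)(C)C)OC(=O)/C=C/C=C(C)\C=C\C(C)=C/C[C@H](OC)C[C@H](O)/C=C/Br | intermediate
30 | 24-membered (2E,4Z,6E,8Z,14E,16E,18E,20E)-octaene macrolactone, 11-OMe, 13-OH, side chain CH(Me)CH(OAc)CH(Me)NHBoc | CO[C@@H]1C[C@H](O)/C=C/C=C/C=C(C)/C=C/[C@@H](C)[C@H]([C@H](C)[C@H](OC(C)=O)[C@@H](C)NC(=O)OC(C)(C)C)OC(=O)/C=C/C=C(C)\C=C\C(C)=C/C1 | intermediate (not isolated)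
31 | 13-O-descarbamoyl-25-O-acetyl-N-deacetyl-N-Boc-superstolide A | CO[C@@H]1C[C@H](O)[C@@H]2C=C[C@@H]3/C=C(C)/C=C/[C@@H](C)[C@H]([C@H](C)[C@H](OC(C)=O)[C@@H](C)NC(=O)OC(C)(C)C)OC(=O)/C=C/C=C(C)\C=C\[C@]3(C)[C@@H]2C1 | intermediate
32 | 25-O-acetyl-N-deacetyl-N-Boc-superstolide A | CO[C@@H]1C[C@H](OC(N)=O)[C@@H]2C=C[C@@H]3/C=C(C)/C=C/[C@@H](C)[C@H]([C@H](C)[C@H](OC(C)=O)[C@@H](C)NC(=O)OC(C)(C)C)OC(=O)/C=C/C=C(C)\C=C\[C@]3(C)[C@@H]2C1 | intermediate
33 | superstolide A | CO[C@@H]1C[C@H](OC(N)=O)[C@@H]2C=C[C@@H]3/C=C(C)/C=C/[C@@H](C)[C@H]([C@H](C)[C@H](O)[C@@H](C)NC(C)=O)OC(=O)/C=C/C=C(C)\C=C\[C@]3(C)[C@@H]2C1 | target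

## Totals and risk

Total steps: 26.
Longest linear sequence: 14 (11 → 12 → 13 → 16 → 17 → 18 → 19 → 20 → 25 → 26 → 28 → 29 → 31 → 32 → 33).

Three steps most likely to fail:

1. **Step 24 (proposed new electrochemical macrocyclisation).** Risks are intermolecular coupling, protodehalogenation and Ni-mediated polyene isomerisation. Fallback with known chemistry: make C15–C16 by an ordinary intermolecular Stille coupling, using an alkenylstannane prepared from 25 with Bu3SnCHBr2/CrCl2 in place of step 21 and the alkenyl bromide of 10. Then close the 24-membered ring by intramolecular Horner–Wadsworth–Emmons olefination at C2=C3 (LiCl, i-Pr2NEt, high dilution); the same transannular Diels–Alder follows.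

2. **Step 5 (iodo-Wittig on the lactol).** Risks are slow lactol opening, β-elimination of methoxide and a modest Z:E ratio. Fallback: Still–Gennari olefination of 5 to the (Z)-2-methyl enoate (C7 as ester), DIBAL/MnO2 and Takai iodination to a C6 iodide, then Stille coupling with (Z)-3-(tributylstannyl)but-2-enal. This moves the sp2–sp2 disconnection from C7–C8 to C5–C6.

3. **Step 26 (Boc cleavage and O→N acetyl transfer on the full polyene).** Risks are Lewis-acid damage to the diene and trienoate and acyl scrambling. Fallback: after acylating C23–OH on the simple alkenyl iodide 20, cleave the Boc group there (TFA, then NaHCO3 for the acetyl shift) and mask the freed C25–OH as a TES ether. Carry this through the sequence and finish with HF·pyridine desilylation.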